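The route rests on ring B (C4a, C5, C6, C7, C8, C8a): its C5 ketone, the ester on C6 and the hexadecyl-bearing C7 make it a cyclohexenone that a ketodiester (C4a, C5, C6) and an enone (C7, C8, C8a) can deliver by conjugate addition plus condensation. Cutting C4a–C8a and C6=C7 leads to dimethyl 3-oxopentanedioate and the E-enone methyl 5-oxohenicos-3-enoate (CH2CO2Me on the β-carbon, hexadecyl on the ketone); one chiral-amine-catalysed Michael–Knoevenagel operation closes ring B and sets C8a. The C4a ester is then kept as a handle: it carries the C4a–C4 bond formation, blocks the ring fusion while ring A is closed at C1–C2, and leaves last, so that C4a is protonated from the convex face (cis fusion).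

Key step: step 3

Remark on the chemistry: the target SMILES is read as the cis-fused (1S,4R,4aS,8aR) decalin with H4a, H8a and H4 on one face and H1 on the other, which is why C4a is set by a final kinetic protonation; methyl glyoxylate 11 is taken as commercial and used freshly depolymerised.

Step 1
Reactants: 1 heptadecanoyl chloride; 2 tributyl(vinyl)stannane
Product: 3 nonadec-1-en-3-one
Conditions: PdCl2(PPh3)2 (2 mol %), BHT (trace), THF, 60 °C
Reagents that add atoms: none
Why: Stille acylation: the acyl chloride adds to zerovalent palladium (formed from the divalent precatalyst), the vinyl group is transferred from tin and reductive elimination gives the vinyl ketone in one step; no stereocentre is formed and BHT holds back polymerisation.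

Step 2
Reactants: 3 nonadec-1-en-3-one; 4 methyl but-3-enoate (3 equiv)
Product: 5 methyl (E)-5-oxohenicos-3-enoate
Conditions: second-generation Grubbs catalyst (3 mol %), 1,4-benzoquinone (10 mol %), CH2Cl2, 40 °C
Reagents that add atoms: none
Why: Olefin cross-metathesis of an electron-poor vinyl ketone that does not homodimerise with an excess of a simple terminal alkene should give the E-enone, and benzoquinone suppresses ruthenium hydride migration of the alkene; 5 is used promptly because its C2 methylene is acidic.

Step 3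
Reactants: 5 methyl (E)-5-oxohenicos-3-enoate; 6 dimethyl 3-oxopentanedioate (1.5 equiv)
Product: 8 dimethyl (1S,6S)-4-hexadecyl-6-(2-methoxy-2-oxoethyl)-2-oxocyclohex-3-ene-1,3-dicarboxylate, via Michael adduct 7 (not isolated)
Conditions: 9-amino-9-deoxy-epi-quinine (20 mol %), 2-fluorobenzoic acid (40 mol %), 4 Å MS, toluene, 25 → 45 °C, 5 added over 6 h
Reagents that add atoms: none
Why: The primary amine condenses with the C7 ketone of 5 to an iminium ion while its protonated quinuclidine holds the enol of 6, so that one doubly activated methylene adds to C8a (bond C4a–C8a) and the other (C6) then attacks the C7 iminium carbon and expels the amine (bond C6=C7), water being the only by-product. The closest known reaction type is the chiral primary-amine-catalysed Michael addition of 1,3-dicarbonyl compounds to enones followed by intramolecular Knoevenagel condensation to cyclohexenones. Ring B closes by 6-exo-trig addition of C6 to the exocyclic C7=N (or C7=O) bond. C8a is set by the catalyst, which leaves one face of the E-iminium open (the quinidine-derived pseudo-enantiomer is the alternative should the opposite sense result), whereas C4a is a labile β-keto ester centre drawn trans that becomes quaternary in step 7 and is finally set in step 9. The step needs conjugate addition at C8a to outrun dienamine formation and self-addition through the acidic C2 methylene of 5, which the acid co-catalyst, the excess of the more acidic 6 and the slow addition of 5 should secure; the ester-conjugated tautomer of 5 is electrophilic at the same carbon, so alkene migration does no harm. Closure through C6 should win over an enamine aldol from the hexadecyl α-carbon onto C5 because C6 is the only doubly activated nucleophile left in 7.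

Step 4
Reactants: 8 dimethyl (1S,6S)-4-hexadecyl-6-(2-methoxy-2-oxoethyl)-2-oxocyclohex-3-ene-1,3-dicarboxylate
Product: 9 1-(4-methoxybenzyl) 3-methyl (1S,6S)-4-hexadecyl-6-(2-methoxy-2-oxoethyl)-2-oxocyclohex-3-ene-1,3-dicarboxylate
Conditions: 4-MeOC6H4CH2OH (3 equiv), DMAP (30 mol %), 4 Å MS, toluene, 110 °C, N2
Reagents that add atoms: 4-methoxybenzyl alcohol, COc1ccc(CO)cc1
Why: DMAP-catalysed transesterification of an enolisable β-keto ester (acylketene pathway) should exchange only the C4a ester, the one ester flanked by the ketone and an α-hydrogen, while the conjugated C6 ester and the C1 acetate ester stay methyl; this gives the C4a carboxyl an acid-labile label for step 9 and does not touch C8a.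

Step 5
Reactants: 1 heptadecanoyl chloride
Product: 10 1-(triphenylphosphoranylidene)octadecan-2-one
Conditions: Ph3PCH3Br (2.1 equiv), n-BuLi (2.05 equiv), THF, 0 °C; then 1, −78 → 25 °C
Reagents that add atoms: methyltriphenylphosphonium bromide, C[P+](c1ccccc1)(c1ccccc1)c1ccccc1.[Br-]
Why: C-acylation of methylenetriphenylphosphorane by an acid chloride, with the second equivalent of ylide taking the proton (transylidation), is the standard entry to acyl-stabilised ylides.

Step 6
Reactants: 10 1-(triphenylphosphoranylidene)octadecan-2-one; 11 methyl glyoxylate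
Product: 12 methyl (E)-4-oxoicos-2-enoate
Conditions: toluene, 25 → 60 °C
Reagents that add atoms: none
Why: Wittig olefination of the reactive aldehyde with an acyl-stabilised ylide should give the E-alkene.

Step 7
Reactants: 9 1-(4-methoxybenzyl) 3-methyl (1S,6S)-4-hexadecyl-6-(2-methoxy-2-oxoethyl)-2-oxocyclohex-3-ene-1,3-dicarboxylate; 12 methyl (E)-4-oxoicos-2-enoate (1.3 equiv)
Product: 13 1-(4-methoxybenzyl) 3-methyl (1S,6S)-4-hexadecyl-1-[(2R,3Z)-1-methoxy-1-oxo-4-(trifluoromethylsulfonyloxy)icos-3-en-2-yl]-6-(2-methoxy-2-oxoethyl)-2-oxocyclohex-3-ene-1,3-dicarboxylate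
Conditions: NaN(SiMe3)2 (1.05 equiv), THF, −78 °C; then 12 and 2-[N,N-bis(trifluoromethylsulfonyl)amino]-5-chloropyridine (1.5 equiv) added together, −78 → −40 °C
Reagents that add atoms: 2-[N,N-bis(trifluoromethylsulfonyl)amino]-5-chloropyridine, Clc1ccc(N(S(=O)(=O)C(F)(F)F)S(=O)(=O)C(F)(F)F)nc1
Why: Tandem conjugate addition–enolate trapping: the stabilised C4a sodium enolate adds to the doubly activated alkene of 12 at the carbon β to the ketone (α to the ester), the usual regiochemistry of 4-oxo-2-enoates, and the ketone enolate born from the s-cis enone is O-sulfonylated at once, which fixes the double bond at C2=C3 with the oxygen cis to C4 (Z); the acceptor should enter anti to the C8a side chain, and the two centres formed here (C4a and C4) are provisional, since step 8 re-sets C4 and step 9 re-sets C4a.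

Step 8
Reactants: 13 1-(4-methoxybenzyl) 3-methyl (1S,6S)-4-hexadecyl-1-[(2R,3Z)-1-methoxy-1-oxo-4-(trifluoromethylsulfonyloxy)icos-3-en-2-yl]-6-(2-methoxy-2-oxoethyl)-2-oxocyclohex-3-ene-1,3-dicarboxylate
Product: 14 4a-(4-methoxybenzyl) 1,4,6-trimethyl (1S,4R,4aS,8aS)-2,7-dihexadecyl-5-oxo-1,4,4a,5,8,8a-hexahydronaphthalene-1,4,4a,6-tetracarboxylate
Conditions: LiN(i-Pr)2 (3.2 equiv), THF, −78 → −40 °C; ZnCl2 (3.5 equiv), → 0 °C; Pd(dba)2 (5 mol %), P(t-Bu)3 (10 mol %), 25–45 °C; aq NH4Cl, 0 °C
Reagents that add atoms: none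
Why: Negishi-type α-alkenylation of an ester enolate: the amide base first turns the acidic ring B enone into its dienolate (which protects it), then removes C4–H and one C1–H, zinc exchange gives weakly basic enolates, zerovalent palladium inserts into the C2–O bond of the alkenyl triflate and the divalent alkenylpalladium couples with the unstabilised C1 zinc enolate, which closes the six-membered ring A at C1–C2 and leaves the alkene at C2=C3; C1 is set in this bond-forming event with its ester pseudo-equatorial (the axial position clashes 1,3 with the angular C4a ester) and is not re-enolised, and C4 is set on work-up by protonation of its zinc dienolate at C4 on the face opposite the angular ester.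

Step 9
Reactants: 14 4a-(4-methoxybenzyl) 1,4,6-trimethyl (1S,4R,4aS,8aS)-2,7-dihexadecyl-5-oxo-1,4,4a,5,8,8a-hexahydronaphthalene-1,4,4a,6-tetracarboxylate
Product: 16 trimethyl (1S,4R,4aS,8aR)-2,7-dihexadecyl-5-oxo-1,4,4a,5,8,8a-hexahydronaphthalene-1,4,6-tricarboxylate, via β-keto acid 15 (not isolated)
Conditions: CF3CO2H (5 vol %), anisole (5 equiv), CH2Cl2, 0 °C; evaporate; toluene, 50 °C
Reagents that add atoms: none
Why: Acidolysis of the 4-methoxybenzyl ester leaves a β-keto acid that loses CO2 through the C4a=C5 enol, and this enol is protonated at C4a on its convex face, the face of H8a away from C1 and C3 of ring A, which should give the cis ring fusion under kinetic control; no base is present, so C1, C4, the new C4a centre and the skipped C2=C3 alkene stay as they are, and the three methyl esters are inert to the acid.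

Compound list
1 | heptadecanoyl chloride | CCCCCCCCCCCCCCCCC(Cl)=O | starting material
2 | tributyl(vinyl)stannane | C=C[Sn](CCCC)(CCCC)CCCC | starting material
3 | nonadec-1-en-3-one | C=CC(=O)CCCCCCCCCCCCCCCC | intermediate
4 | methyl but-3-enoate | C=CCC(=O)OC | starting material
5 | methyl (E)-5-oxohenicos-3-enoate | COC(=O)C/C=C/C(=O)CCCCCCCCCCCCCCCC | intermediate
6 | dimethyl 3-oxopentanedioate | COC(=O)CC(=O)CC(=O)OC | starting material
7 | dimethyl 2-[(3S)-1-methoxy-1,5-dioxohenicosan-3-yl]-3-oxopentanedioate (Michael adduct; C2 of the glutarate unit labile) | COC(=O)C[C@@H](C(C(=O)OC)C(=O)CC(=O)OC)CC(=O)CCCCCCCCCCCCCCCC | intermediate (not isolated)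
8 | dimethyl (1S,6S)-4-hexadecyl-6-(2-methoxy-2-oxoethyl)-2-oxocyclohex-3-ene-1,3-dicarboxylate (trans; C1 labile) | COC(=O)C[C@@H]1CC(CCCCCCCCCCCCCCCC)=C(C(=O)OC)C(=O)[C@H]1C(=O)OC | intermediate
9 | 1-(4-methoxybenzyl) 3-methyl (1S,6S)-4-hexadecyl-6-(2-methoxy-2-oxoethyl)-2-oxocyclohex-3-ene-1,3-dicarboxylate | COC(=O)C[C@@H]1CC(CCCCCCCCCCCCCCCC)=C(C(=O)OC)C(=O)[C@H]1C(=O)OCc1ccc(OC)cc1 | intermediate
10 | 1-(triphenylphosphoranylidene)octadecan-2-one | CCCCCCCCCCCCCCCCC(=O)C=P(c1ccccc1)(c1ccccc1)c1ccccc1 | intermediate
11 | methyl glyoxylate | COC(=O)C=O | starting material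
12 | methyl (E)-4-oxoicos-2-enoate | COC(=O)/C=C/C(=O)CCCCCCCCCCCCCCCC | intermediate
13 | 1-(4-methoxybenzyl) 3-methyl (1S,6S)-4-hexadecyl-1-[(2R,3Z)-1-methoxy-1-oxo-4-(trifluoromethylsulfonyloxy)icos-3-en-2-yl]-6-(2-methoxy-2-oxoethyl)-2-oxocyclohex-3-ene-1,3-dicarboxylate (new side chain trans to the C6 side chain) | COC(=O)C[C@@H]1CC(CCCCCCCCCCCCCCCC)=C(C(=O)OC)C(=O)[C@]1([C@H](C(=O)OC)/C=C(\OS(=O)(=O)C(F)(F)F)CCCCCCCCCCCCCCCC)C(=O)OCc1ccc(OC)cc1 | intermediate
14 | 4a-(4-methoxybenzyl) 1,4,6-trimethyl (1S,4R,4aS,8aS)-2,7-dihexadecyl-5-oxo-1,4,4a,5,8,8a-hexahydronaphthalene-1,4,4a,6-tetracarboxylate (trans-fused, angular ester on C4a) | CCCCCCCCCCCCCCCCC1=C[C@@H](C(=O)OC)[C@]2(C(=O)OCc3ccc(OC)cc3)C(=O)C(C(=O)OC)=C(CCCCCCCCCCCCCCCC)C[C@H]2[C@@H]1C(=O)OC | intermediate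
15 | (1S,4R,4aS,8aS)-2,7-dihexadecyl-1,4,6-tris(methoxycarbonyl)-5-oxo-1,4,4a,5,8,8a-hexahydronaphthalene-4a-carboxylic acid | CCCCCCCCCCCCCCCCC1=C[C@@H](C(=O)OC)[C@]2(C(=O)O)C(=O)C(C(=O)OC)=C(CCCCCCCCCCCCCCCC)C[C@H]2[C@@H]1C(=O)OC | intermediate (not isolated)
16 | trimethyl (1S,4R,4aS,8aR)-2,7-dihexadecyl-5-oxo-1,4,4a,5,8,8a-hexahydronaphthalene-1,4,6-tricarboxylate (CNP0149813.1; cis-fused) | CCCCCCCCCCCCCCCCC1=C[C@@H](C(=O)OC)[C@H]2C(=O)C(C(=O)OC)=C(CCCCCCCCCCCCCCCC)C[C@H]2[C@@H]1C(=O)OC | target

Total step count: 9 steps. Longest linear sequence: 7 steps (steps 1, 2, 3, 4, 7, 8, 9 from heptadecanoyl chloride); steps 5 and 6 make the acceptor 12 in a side branch.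

Steps most likely to fail

Step 3. The primary amine may be drained into the conjugated dienamine of 5 or the enamino ester of 6, 5 may add to itself through its acidic C2 methylene, facial control at C8a may be poor, or the sequence may stop at the open adduct. The fallback gives up covalent activation of the ketone: a cinchona-derived tertiary amine–squaramide deprotonates 6 and hydrogen-bonds the enone. It sets out from 5 and 6, the Michael adduct 7 is isolated, and a separate piperidinium acetate Knoevenagel condensation (toluene, removal of water) closes ring B, so that the route is rejoined at 8. No new compound is made.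

Step 7. The transient ketone enolate may take a proton from the acidic C8 methylene of ring B, or revert by retro-Michael reaction, before it is sulfonylated, so that the position of the enol double bond is lost; the hindered quaternary C–C bond may also form slowly. The fallback has no free enolate until the trapping event. It sets out from 9, which is O-silylated (Me3SiCl, Et3N) to the silyl enol ether F1. A Me3SiOTf-promoted Mukaiyama–Michael addition of F1 to 12 gives the adduct directly as the C2–O silyl enol ether F2, because the acceptor oxygen is silylated in the addition itself. Fluoride-catalysed sulfonylation with C4F9SO2F turns F2 into the alkenyl nonaflate F3, which takes the place of 13 in step 8 and rejoins the route at 14.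

Step 8. The ring B dienolate (through C8) or the C4 dienolate may capture the alkenylpalladium, the amide base may eliminate the triflate to an alkyne, or the C1 methylene may not be metalated next to the more acidic sites. The fallback masks ring B first. It sets out from 13, which t-BuMe2SiOTf and Et3N convert into the 2-silyloxy diene F4; ring B then has no acidic proton and cannot act as a carbon nucleophile. The same zinc enolate coupling, now needing only the two ester sites, gives the bicyclic silyl dienol ether F5. The acid of step 9 removes the silyl group and the 4-methoxybenzyl ester together, and the route is rejoined at 15 and so at 16.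

Further compounds
F0 | step 3 | none | none
F1 | step 7 | 1-(4-methoxybenzyl) 3-methyl (6S)-4-hexadecyl-6-(2-methoxy-2-oxoethyl)-2-(trimethylsilyloxy)cyclohexa-1,3-diene-1,3-dicarboxylate | COC(=O)C[C@@H]1CC(CCCCCCCCCCCCCCCC)=C(C(=O)OC)C(O[Si](C)(C)C)=C1C(=O)OCc1ccc(OC)cc1
F2 | step 7 | 1-(4-methoxybenzyl) 3-methyl (1S,6S)-4-hexadecyl-1-[(2R,3Z)-1-methoxy-1-oxo-4-(trimethylsilyloxy)icos-3-en-2-yl]-6-(2-methoxy-2-oxoethyl)-2-oxocyclohex-3-ene-1,3-dicarboxylate | COC(=O)C[C@@H]1CC(CCCCCCCCCCCCCCCC)=C(C(=O)OC)C(=O)[C@]1([C@H](C(=O)OC)/C=C(\O[Si](C)(C)C)CCCCCCCCCCCCCCCC)C(=O)OCc1ccc(OC)cc1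
F3 | step 7 | 1-(4-methoxybenzyl) 3-methyl (1S,6S)-4-hexadecyl-1-[(2R,3Z)-1-methoxy-4-(nonafluorobutylsulfonyloxy)-1-oxoicos-3-en-2-yl]-6-(2-methoxy-2-oxoethyl)-2-oxocyclohex-3-ene-1,3-dicarboxylate | COC(=O)C[C@@H]1CC(CCCCCCCCCCCCCCCC)=C(C(=O)OC)C(=O)[C@]1([C@H](C(=O)OC)/C=C(\OS(=O)(=O)C(F)(F)C(F)(F)C(F)(F)C(F)(F)F)CCCCCCCCCCCCCCCC)C(=O)OCc1ccc(OC)cc1
F4 | step 8 | 1-(4-methoxybenzyl) 3-methyl (1S,6R)-2-(tert-butyldimethylsilyloxy)-4-hexadecyl-1-[(2R,3Z)-1-methoxy-1-oxo-4-(trifluoromethylsulfonyloxy)icos-3-en-2-yl]-6-(2-methoxy-2-oxoethyl)cyclohexa-2,4-diene-1,3-dicarboxylate | COC(=O)C[C@@H]1C=C(CCCCCCCCCCCCCCCC)C(C(=O)OC)=C(O[Si](C)(C)C(C)(C)C)[C@]1([C@H](C(=O)OC)/C=C(\OS(=O)(=O)C(F)(F)F)CCCCCCCCCCCCCCCC)C(=O)OCc1ccc(OC)cc1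
F5 | step 8 | 4a-(4-methoxybenzyl) 1,4,6-trimethyl (1S,4R,4aS,8aS)-5-(tert-butyldimethylsilyloxy)-2,7-dihexadecyl-1,4,4a,8a-tetrahydronaphthalene-1,4,4a,6-tetracarboxylate | CCCCCCCCCCCCCCCCC1=C[C@@H](C(=O)OC)[C@]2(C(=O)OCc3ccc(OC)cc3)C(O[Si](C)(C)C(C)(C)C)=C(C(=O)OC)C(CCCCCCCCCCCCCCCC)=C[C@H]2[C@@H]1C(=O)OC
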